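**Plan**

1. The hardest feature is the C3–C1' bond between the chromone and a very electron-rich, ortho-methoxylated B ring, which must be made while the oxidation- and acid-sensitive C8 prenyl group sits on a 1,2,3,4-tetrasubstituted A ring.
2. The retrosynthesis cuts C3–C1' and O1–C2 in one operation, giving an o-hydroxyaryl enaminone and unfunctionalised 1,2,4-trimethoxybenzene. It then cuts C2 (amide acetal) and C8–CH2 (retro-Claisen to a 4-O-(1,1-dimethylallyl) ether), arriving at 2,4-dihydroxyacetophenone.
3. The enabling feature is that C1' lies para to the 4'-OMe and ortho to the 2'-OMe, so ring B is 1,2,4-trimethoxybenzene joined through its innately most reactive C5–H. That ring is also the most easily oxidised π-system present, well below the prenyl olefin. C3 is the nucleophilic α-carbon of a vinylogous amide, and the phenol oxygen (O1) is placed to close ring C.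
4. In the forward direction ring A is completed first (C8 prenyl by aromatic Claisen, then 7-OMe), C2 is added as the enaminone, and ring C closes in the same anodic operation that attaches ring B.
5. The target has no stereocentre and no stereogenic double bond, so there is no stereochemistry to control.

Key step: step 6

Remark: because the target is achiral, "single enantiomer" needs no stereocontrol. The E geometry of the enaminone and the stereocentres of the transient intermediates 5 and 11 are lost on the way to the product.

**Route**

Step 1
Reactants: 1 2,4-dihydroxyacetophenone; 2 3-chloro-3-methylbut-1-yne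
Product: 3 1-[2-hydroxy-4-(2-methylbut-3-yn-2-yloxy)phenyl]ethanone
Conditions: K2CO3, KI (cat.), CuI (cat.), acetone, reflux
Reagents that add atoms: none
Why: Williamson-type O-alkylation (copper-assisted substitution of a tertiary propargylic chloride) should take place only at the more acidic, non-chelated 4-OH, since the 2-OH is tied up in a hydrogen bond to the acetyl carbonyl.

Step 2
Reactants: 3 1-[2-hydroxy-4-(2-methylbut-3-yn-2-yloxy)phenyl]ethanone
Product: 4 1-[2-hydroxy-4-(2-methylbut-3-en-2-yloxy)phenyl]ethanone
Conditions: H2 (1 atm), Lindlar catalyst (Pd/CaCO3, Pb), quinoline, EtOAc, rt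
Reagents that add atoms: none
Why: Lindlar semihydrogenation should stop at the terminal alkene because the poisoned palladium surface binds the alkyne far more strongly than the olefin and leaves the aryl ketone untouched.

Step 3
Reactants: 4 1-[2-hydroxy-4-(2-methylbut-3-en-2-yloxy)phenyl]ethanone
Product: 6 1-[2,4-dihydroxy-3-(3-methylbut-2-enyl)phenyl]ethanone, via dienone 5 (not isolated)
Conditions: PhNEt2, 140 °C, Ar
Reagents that add atoms: none
Why: Aromatic ortho-Claisen ([3,3]-sigmatropic) rearrangement through dienone 5 should deliver the allyl terminus to C3, the position flanked by both oxygens that has the higher double-bond character to C4 in the chelated 2-hydroxyaryl ketone, and the allylic inversion turns the 1,1-dimethylallyl ether into the linear 3-methylbut-2-enyl group before enolisation restores the arene.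

Step 4
Reactants: 6 1-[2,4-dihydroxy-3-(3-methylbut-2-enyl)phenyl]ethanone
Product: 7 1-[2-hydroxy-4-methoxy-3-(3-methylbut-2-enyl)phenyl]ethanone
Conditions: MeI (1.1 equiv), K2CO3, acetone, reflux
Reagents that add atoms: iodomethane, CI
Why: Williamson methylation should be selective for the free 4-OH because the 2-OH stays locked in the intramolecular hydrogen bond to the ketone and is far less nucleophilic under carbonate conditions.

Step 5
Reactants: 7 1-[2-hydroxy-4-methoxy-3-(3-methylbut-2-enyl)phenyl]ethanone
Product: 8 (E)-3-(dimethylamino)-1-[2-hydroxy-4-methoxy-3-(3-methylbut-2-enyl)phenyl]prop-2-en-1-one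
Conditions: DMF-DMA (2.5 equiv), toluene, 90 °C
Reagents that add atoms: N,N-dimethylformamide dimethyl acetal, COC(OC)N(C)C
Why: Condensation of the methyl ketone with the amide acetal (enaminone formation) should give the E-vinylogous amide, a standard reaction of o-hydroxyacetophenones in which the chelated phenol is left free.

Step 6
Reactants: 8 (E)-3-(dimethylamino)-1-[2-hydroxy-4-methoxy-3-(3-methylbut-2-enyl)phenyl]prop-2-en-1-one; 9 1,2,4-trimethoxybenzene
Product: 12 prebarbigerone [7-methoxy-8-(3-methylbut-2-enyl)-3-(2,4,5-trimethoxyphenyl)chromen-4-one], via α-aryl enaminone 10 (not isolated), via aminal 11 (not isolated)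
Conditions: undivided cell, graphite anode, Pt cathode, constant current at low current density (ca. 2.2 F/mol), 9 (3 equiv), nBu4NPF6, HFIP/CH2Cl2, 0 °C to rt, 8 added slowly during the electrolysis
Reagents that add atoms: none
Why: Proposed new method: anodic one-electron oxidation of the excess 1,2,4-trimethoxybenzene 9 (expected to be oxidised several hundred millivolts before the trisubstituted prenyl olefin) in HFIP should give an arene radical cation that is captured at its C5–H position (para to the 2-OMe, ortho to the 4-OMe) by the nucleophilic α-carbon of the vinylogous amide 8, and a second electron transfer with loss of H+ re-aromatises the ring to the α-aryl enaminone 10 (present as its Cα-protonated iminium form). The chelated phenol then adds to the iminium carbon in a 6-exo-trig closure that forms the O1–C2 bond of the pyranone ring (aminal 11), and E1cB loss of dimethylamine gives the chromone, while protons are reduced to H2 at the cathode. The closest known reaction types are the radical-cation C–H substitution of alkoxyarenes by β-dicarbonyl carbon nucleophiles with iodine(III) in HFIP, anodic dehydrogenative aryl C–H/C–H cross-coupling in HFIP, and the oxidative or photoredox C–H functionalisation/chromone-annulation cascades of o-hydroxyaryl enaminones with heteroatom or aryl radicals; what is new is an unfunctionalised arene radical cation as the aryl donor. No stereocentre is formed. The step needs (i) cross- over homo-coupling, secured by the much higher π-nucleophilicity of the enaminone compared with neutral 9, (ii) C5 regiochemistry on 9, which is its innate site of substitution and maps directly onto the 2',4',5'-trimethoxy pattern, (iii) arylation at the α- and not the nitrogen-bearing carbon, which follows from the enamine polarisation, and (iv) survival of the prenyl group and of the product, secured by keeping 8 at low stationary concentration and 9 in excess as the preferred electron donor, the aryl ring of 12 being deactivated by the chromone.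

**Compound list**

1 | 2,4-dihydroxyacetophenone | CC(=O)c1ccc(O)cc1O | starting material
2 | 3-chloro-3-methylbut-1-yne | CC(C)(Cl)C#C | starting material
3 | 1-[2-hydroxy-4-(2-methylbut-3-yn-2-yloxy)phenyl]ethanone | CC(=O)c1ccc(OC(C)(C)C#C)cc1O | intermediate
4 | 1-[2-hydroxy-4-(2-methylbut-3-en-2-yloxy)phenyl]ethanone | CC(=O)c1ccc(OC(C)(C)C=C)cc1O | intermediate
5 | 4-acetyl-3-hydroxy-2-(3-methylbut-2-enyl)cyclohexa-3,5-dien-1-one (Claisen dienone, racemic at C2, not isolated) | CC(=O)C1=C(O)C(CC=C(C)C)C(=O)C=C1 | intermediate
6 | 1-[2,4-dihydroxy-3-(3-methylbut-2-enyl)phenyl]ethanone | CC(=O)c1ccc(O)c(CC=C(C)C)c1O | intermediate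
7 | 1-[2-hydroxy-4-methoxy-3-(3-methylbut-2-enyl)phenyl]ethanone | CC(=O)c1ccc(OC)c(CC=C(C)C)c1O | intermediate
8 | (E)-3-(dimethylamino)-1-[2-hydroxy-4-methoxy-3-(3-methylbut-2-enyl)phenyl]prop-2-en-1-one | CN(C)/C=C/C(=O)c1ccc(OC)c(CC=C(C)C)c1O | intermediate
9 | 1,2,4-trimethoxybenzene | COc1ccc(OC)c(OC)c1 | starting material
10 | 3-(dimethylamino)-1-[2-hydroxy-4-methoxy-3-(3-methylbut-2-enyl)phenyl]-2-(2,4,5-trimethoxyphenyl)prop-2-en-1-one (double-bond geometry not defined, not isolated) | CN(C)C=C(C(=O)c1ccc(OC)c(CC=C(C)C)c1O)c1cc(OC)c(OC)cc1OC | intermediate
11 | 2-(dimethylamino)-7-methoxy-8-(3-methylbut-2-enyl)-3-(2,4,5-trimethoxyphenyl)chroman-4-one (diastereomer mixture, not isolated) | CN(C)C1Oc2c(CC=C(C)C)c(OC)ccc2C(=O)C1c1cc(OC)c(OC)cc1OC | intermediate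
12 | prebarbigerone, 7-methoxy-8-(3-methylbut-2-enyl)-3-(2,4,5-trimethoxyphenyl)chromen-4-one | COc1cc(OC)c(-c2coc3c(CC=C(C)C)c(OC)ccc3c2=O)cc1OC | target

**Count**

Total steps: 6. Longest linear sequence: 6 steps (from 1 to 12).

**Steps most likely to fail, with fallbacks**

Step 6 (proposed new method). The arene radical cation may be consumed by homo-coupling or over-oxidation, the enaminone may be oxidised in competition and couple at the wrong carbon, or it may cyclise in the acidic fluorinated solvent to the 3-unsubstituted chromone before the C–C bond forms. The fallback uses known chemistry and sets out from 8. Iodine in CHCl3 at rt should effect iodocyclisation with loss of dimethylamine to 3-iodo-7-methoxy-8-(3-methylbut-2-enyl)chromen-4-one F1. Suzuki–Miyaura coupling of F1 with (2,4,5-trimethoxyphenyl)boronic acid (Pd(dppf)Cl2, K2CO3, dioxane/water, 80 °C) then comes back to the route at 12.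

Step 3. The sigmatropic shift may deliver the allyl unit to C5 instead of C3, and the ortho-prenyl phenol formed may cyclise on prolonged heating to a 2,2-dimethylchroman. The fallback replaces the rearrangement by a halogen-directed cross-coupling and sets out from 1. Iodination with I2/HIO3 in aqueous ethanol should take place between the two hydroxyl groups to give 1-(2,4-dihydroxy-3-iodophenyl)ethanone F2. Selective methylation of the 4-OH (MeI, K2CO3, acetone) gives 1-(2-hydroxy-3-iodo-4-methoxyphenyl)ethanone F3. Stille coupling of F3 with tributyl(3-methylbut-2-enyl)stannane (Pd(PPh3)4, DMF, 90 °C) should install the linear prenyl group and comes back to the route at 7, bypassing steps 1 to 4.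

Step 1. Substitution at the tertiary propargylic chloride may be sluggish, with elimination of the chloride to the enyne and incomplete conversion of the phenol. The fallback sets out from 1 and uses a Pd(0)-catalysed Tsuji–Trost O-allylation with tert-butyl 2-methylbut-3-en-2-yl carbonate (Pd(PPh3)4, THF, 0 °C). Under kinetic control this should attack the more substituted allyl terminus and give the 1,1-dimethylallyl ether directly, coming back to the route at 4 and bypassing steps 1 and 2. No new compound is made.

**Further compounds**

F1 | step 6 | 3-iodo-7-methoxy-8-(3-methylbut-2-enyl)chromen-4-one | COc1ccc2c(=O)c(I)coc2c1CC=C(C)C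
F2 | step 3 | 1-(2,4-dihydroxy-3-iodophenyl)ethanone | CC(=O)c1ccc(O)c(I)c1O
F3 | step 3 | 1-(2-hydroxy-3-iodo-4-methoxyphenyl)ethanone | CC(=O)c1ccc(OC)c(I)c1O
F0 | step 1 | none | none
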